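**Retrosynthetic overview**

1. The target is a (2S)-flavanone (aromatic ring A, dihydropyranone ring C, 2-phenyl ring B) with a 4-hydroxy-2-pyranone (ring D) on C6 and a prenyl group on C8. The plan rests on C2, which is benzylic and α to O1 and lies six atoms from C3 along C3–C4–C4a–C8a–O1–C2.
2. Ring C is closed last by the C2–C3 bond: a rhodium carbenoid at C3, made from the α-diazo ketone on C4, inserts into one enantiotopic C–H bond of the O1-benzyl ether. Desilylation and MOM removal then give the target.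
3. The diazo ketone comes from the hexasubstituted acetophenone by diazo transfer, and the C6–ring D bond from Suzuki–Miyaura coupling of an aryl bromide with the pyranone 3-boronate.
4. Ring A is dressed from 2,4,6-trihydroxyacetophenone: 4-O-dimethylpropargylation, mono-benzylation, bromination ortho to the free phenol, semi-hydrogenation, and Claisen shift to the only free ortho carbon (flavanone C8). The bromine blocks C6 during the shift, and the palladium coupling follows it, so that no aryl–palladium species ever sits ortho to a propargyl or allyl ether.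
5. Ring D is made first, from the dianion of methyl 3-oxopentanoate (acylation, lactonisation), then MOM protection, C3 bromination and borylation. Order of ring formation: D, then C (ring A is bought).

Key step: step 14

Assumption: one antipode of Rh2(PTTL)4 is taken to replace the benzylic hydrogen that leads to 2S; the sense of induction is to be established on the first run.
Remark: in compounds 10–20 the locants are those of the acetophenone (C1 carries the acyl group). Rotamers about the aryl–pyranone axis in 17–22 converge on the target, whose axis carries no stereo-information.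

**Route**

Step 1
Reactants: 1 methyl 3-oxopentanoate; 2 N-methoxy-N-methylpropanamide
Product: 3 methyl 4-methyl-3,5-dioxoheptanoate (racemic at C4, keto–enol mixture)
Conditions: LiN(i-Pr)2 (2.2 equiv), THF, −78 to 0 °C; then 2, −78 to 0 °C; aq. HCl quench
Reagents that add atoms: none
Why: γ-Acylation of a β-keto ester dianion, whose terminal carbanion is the most nucleophilic site; the N-methoxy-N-methylamide gives a chelated tetrahedral adduct that releases the ketone only on work-up, so over-addition is avoided.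

Step 2
Reactants: 3 methyl 4-methyl-3,5-dioxoheptanoate
Product: 4 6-ethyl-4-hydroxy-5-methyl-2H-pyran-2-one
Conditions: DBU, PhMe, 100 °C; then aq. HCl
Reagents that add atoms: none
Why: Base-mediated enol lactonisation of a 3,5-diketo ester (the C5 enol oxygen displaces methoxide at the ester) is the standard closure to 4-hydroxy-2-pyranones.

Step 3
Reactants: 4 6-ethyl-4-hydroxy-5-methyl-2H-pyran-2-one
Product: 5 6-ethyl-4-(methoxymethoxy)-5-methyl-2H-pyran-2-one
Conditions: MOMCl, i-Pr2NEt, CH2Cl2, 0 °C to rt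
Reagents that add atoms: chloromethyl methyl ether, COCCl
Why: O-Alkylation of the vinylogous acid with a hard electrophile under amine base should give mainly the 4-alkoxy-2-pyranone; any 2-alkoxy-4-pyranone isomer is separable and would converge on the same hydroxypyranone after deprotection.

Step 4
Reactants: 5 6-ethyl-4-(methoxymethoxy)-5-methyl-2H-pyran-2-one
Product: 6 3-bromo-6-ethyl-4-(methoxymethoxy)-5-methyl-2H-pyran-2-one
Conditions: NBS, MeCN, 0 °C to rt, dark
Reagents that add atoms: N-bromosuccinimide, O=C1CCC(=O)N1Br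
Why: Electrophilic bromination at C3, the only ring C–H and the nucleophilic β-carbon of the enol ether; ionic conditions in the dark should spare the allylic alkyl groups.

Step 5
Reactants: 6 3-bromo-6-ethyl-4-(methoxymethoxy)-5-methyl-2H-pyran-2-one
Product: 7 6-ethyl-4-(methoxymethoxy)-5-methyl-3-(4,4,5,5-tetramethyl-1,3,2-dioxaborolan-2-yl)-2H-pyran-2-one
Conditions: B2pin2, PdCl2(dppf), KOAc, 1,4-dioxane, 85 °C
Reagents that add atoms: bis(pinacolato)diboron, CC1(C)OB(OC1(C)C)B1OC(C)(C)C(C)(C)O1
Why: Miyaura borylation of an alkenyl bromide (oxidative addition of zerovalent palladium, acetate-assisted transmetalation, reductive elimination) under anhydrous, weakly basic conditions that should leave the MOM acetal and the lactone intact.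

Step 6
Reactants: 8 2,4,6-trihydroxyacetophenone; 9 3-chloro-3-methylbut-1-yne
Product: 10 1-[2,6-dihydroxy-4-(2-methylbut-3-yn-2-yloxy)phenyl]ethanone
Conditions: CuCl2·2H2O (cat.), DBU (1.05 equiv), MeCN, 0 °C
Reagents that add atoms: none
Why: Copper-catalysed propargylic etherification; the 4-OH, para to the acetyl group and not hydrogen-bonded to it, is the most acidic and the only one deprotonated by one equivalent of DBU, and the phenoxide attacks the tertiary carbon.

Step 7
Reactants: 10 1-[2,6-dihydroxy-4-(2-methylbut-3-yn-2-yloxy)phenyl]ethanone; 11 benzyl bromide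
Product: 12 1-[2-(benzyloxy)-6-hydroxy-4-(2-methylbut-3-yn-2-yloxy)phenyl]ethanone
Conditions: K2CO3, acetone, 50 °C
Reagents that add atoms: none
Why: Williamson etherification of one of two equivalent phenols; after the first benzylation the remaining OH is locked in a strong hydrogen bond to the carbonyl group, so the reaction should stop at the mono-ether.

Step 8
Reactants: 12 1-[2-(benzyloxy)-6-hydroxy-4-(2-methylbut-3-yn-2-yloxy)phenyl]ethanone
Product: 13 1-[6-(benzyloxy)-3-bromo-2-hydroxy-4-(2-methylbut-3-yn-2-yloxy)phenyl]ethanone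
Conditions: NBS (1.0 equiv), CH2Cl2, −20 to 0 °C
Reagents that add atoms: N-bromosuccinimide, O=C1CCC(=O)N1Br
Why: Electrophilic aromatic bromination goes ortho to the free chelated phenol in preference to the carbon flanked by the benzyl ether and the bulky tertiary ether, as is general for 2-hydroxy-4,6-dialkoxyacetophenones; the terminal alkyne is inert to NBS without an activator.

Step 9
Reactants: 13 1-[6-(benzyloxy)-3-bromo-2-hydroxy-4-(2-methylbut-3-yn-2-yloxy)phenyl]ethanone
Product: 14 1-[6-(benzyloxy)-3-bromo-2-hydroxy-4-(2-methylbut-3-en-2-yloxy)phenyl]ethanone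
Conditions: H2 (1 atm), Pd/CaCO3 poisoned with Pb(OAc)2, quinoline, EtOAc, rt
Reagents that add atoms: none
Why: Semi-hydrogenation of the terminal alkyne over lead-poisoned palladium with quinoline should stop at the alkene and leave the benzyl ether, the aryl bromide (chosen over an iodide for this reason) and the ketone untouched.

Step 10
Reactants: 14 1-[6-(benzyloxy)-3-bromo-2-hydroxy-4-(2-methylbut-3-en-2-yloxy)phenyl]ethanone
Product: 16 1-[2-(benzyloxy)-5-bromo-4,6-dihydroxy-3-(3-methylbut-2-en-1-yl)phenyl]ethanone, via ortho-prenyl cyclohexadienone 15 (not isolated)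
Conditions: xylenes, 130 °C
Reagents that add atoms: none
Why: Aromatic Claisen rearrangement of the 1,1-dimethylallyl aryl ether; C5 is blocked by bromine, so the allyl unit is delivered with allylic inversion to C3, the only free ortho carbon, and the dienone re-aromatises to the linear prenyl phenol.

Step 11
Reactants: 16 1-[2-(benzyloxy)-5-bromo-4,6-dihydroxy-3-(3-methylbut-2-en-1-yl)phenyl]ethanone; 7 6-ethyl-4-(methoxymethoxy)-5-methyl-3-(4,4,5,5-tetramethyl-1,3,2-dioxaborolan-2-yl)-2H-pyran-2-one
Product: 17 1-[2-(benzyloxy)-5-[6-ethyl-4-(methoxymethoxy)-5-methyl-2-oxo-2H-pyran-3-yl]-4,6-dihydroxy-3-(3-methylbut-2-en-1-yl)phenyl]ethanone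
Conditions: Pd(OAc)2, SPhos, K3PO4, PhMe/H2O, 80 °C
Reagents that add atoms: none
Why: Suzuki–Miyaura coupling with a bulky electron-rich biarylphosphine, which promotes oxidative addition into the electron-rich C–Br bond and reductive elimination of the tetra-ortho-substituted biaryl; the aryl–palladium species has only small hydroxyl groups ortho to it and the prenyl group meta, so no Heck-type cyclisation is open.

Step 12
Reactants: 17 1-[2-(benzyloxy)-5-[6-ethyl-4-(methoxymethoxy)-5-methyl-2-oxo-2H-pyran-3-yl]-4,6-dihydroxy-3-(3-methylbut-2-en-1-yl)phenyl]ethanone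
Product: 18 1-[2-(benzyloxy)-4,6-bis(tert-butyldimethylsilyloxy)-5-[6-ethyl-4-(methoxymethoxy)-5-methyl-2-oxo-2H-pyran-3-yl]-3-(3-methylbut-2-en-1-yl)phenyl]ethanone
Conditions: TBSCl, imidazole, DMAP (cat.), DMF, 45 °C
Reagents that add atoms: tert-butyldimethylsilyl chloride, CC(C)(C)[Si](C)(C)Cl
Why: Imidazole-mediated silylation of both phenols (warming and DMAP for the chelated, doubly flanked 6-OH); silyl ethers are chosen because they place no C–H bond within reach of the later carbenoid, and a silyl triflate is avoided to spare the MOM acetal.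

Step 13
Reactants: 18 1-[2-(benzyloxy)-4,6-bis(tert-butyldimethylsilyloxy)-5-[6-ethyl-4-(methoxymethoxy)-5-methyl-2-oxo-2H-pyran-3-yl]-3-(3-methylbut-2-en-1-yl)phenyl]ethanone
Product: 20 2-diazo-1-[2-(benzyloxy)-4,6-bis(tert-butyldimethylsilyloxy)-5-[6-ethyl-4-(methoxymethoxy)-5-methyl-2-oxo-2H-pyran-3-yl]-3-(3-methylbut-2-en-1-yl)phenyl]ethanone, via trifluoroacetyl diketone 19 (not isolated)
Conditions: LiN(SiMe3)2, THF, −78 °C; CF3CO2CH2CF3; NH4Cl work-up; then MsN3, Et3N, H2O, MeCN, rt
Reagents that add atoms: methanesulfonyl azide, CS(=O)(=O)N=[N+]=[N-]; 2,2,2-trifluoroethyl trifluoroacetate, O=C(OCC(F)(F)F)C(F)(F)F (its CF3CO group is carried only by intermediate 19)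
Why: Detrifluoroacetylative diazo transfer: kinetic enolisation of the methyl ketone and Claisen-type trifluoroacetylation give an activated 1,3-diketone, to which the sulfonyl azide transfers N2 with loss of the trifluoroacetyl group as the N-acyl sulfonamide.

Step 14
Reactants: 20 2-diazo-1-[2-(benzyloxy)-4,6-bis(tert-butyldimethylsilyloxy)-5-[6-ethyl-4-(methoxymethoxy)-5-methyl-2-oxo-2H-pyran-3-yl]-3-(3-methylbut-2-en-1-yl)phenyl]ethanone
Product: 21 (2S)-5,7-bis(tert-butyldimethylsilyloxy)-6-[6-ethyl-4-(methoxymethoxy)-5-methyl-2-oxo-2H-pyran-3-yl]-8-(3-methylbut-2-en-1-yl)-2-phenyl-2,3-dihydro-4H-chromen-4-one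
Conditions: Rh2(PTTL)4 (dirhodium tetrakis[N-phthaloyl-tert-leucinate], 2 mol %; ligand antipode chosen for the 2S flavanone), CH2Cl2, 0 °C to rt, slow addition of 20
Reagents that add atoms: none
Why: Loss of N2 from 20 at the divalent rhodium centre gives an electrophilic carbenoid at C3, which takes one benzylic hydrogen of the O1–CH2Ph group together with its bonding pair in a concerted three-centre transition state and so forms the C2–C3 bond. The closest known reaction type is the rhodium-carboxylate-catalysed intramolecular C–H insertion of ortho-alkoxy α-diazoacetophenones to chroman-4-ones. Ring C is closed by a 1,6-insertion (six-membered ring through C3–C4–C4a–C8a–O1–C2); a 1,5-insertion is excluded because the fifth atom is O1. The two benzylic hydrogens are enantiotopic, so the C2 stereocentre is set by the catalyst alone, the chiral N-phthaloyl-tert-leucinate ligands selecting the hydrogen whose replacement gives 2S. The step needs chemoselectivity for C–H insertion over oxonium ylide formation at O1 (which would end in a 1,2-benzyl Stevens shift to a benzofuranone); this is favoured because the aryl ether oxygen is weakly basic and crowded between the ketone and the prenyl group, while the C–H bond is doubly activated (benzylic and α to oxygen). The 5-O-silyl group offers no C–H bond at insertion distance, the prenyl alkene (meta to the ketone) and ring D cannot reach C3, and slow addition keeps the diazo ketone dilute so that intermolecular cyclopropanation of the prenyl group is suppressed.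

Step 15
Reactants: 21 (2S)-5,7-bis(tert-butyldimethylsilyloxy)-6-[6-ethyl-4-(methoxymethoxy)-5-methyl-2-oxo-2H-pyran-3-yl]-8-(3-methylbut-2-en-1-yl)-2-phenyl-2,3-dihydro-4H-chromen-4-one
Product: 22 (2S)-6-[6-ethyl-4-(methoxymethoxy)-5-methyl-2-oxo-2H-pyran-3-yl]-5,7-dihydroxy-8-(3-methylbut-2-en-1-yl)-2-phenyl-2,3-dihydro-4H-chromen-4-one
Conditions: Bu4NF, AcOH, THF, 0 °C
Reagents that add atoms: none
Why: Fluoride cleaves both aryl silyl ethers, and acetic acid keeps the phenols protonated so that ring C does not open to the chalcone by retro-oxa-Michael reaction, which would racemise C2.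

Step 16
Reactants: 22 (2S)-6-[6-ethyl-4-(methoxymethoxy)-5-methyl-2-oxo-2H-pyran-3-yl]-5,7-dihydroxy-8-(3-methylbut-2-en-1-yl)-2-phenyl-2,3-dihydro-4H-chromen-4-one
Product: 23 (2S)-6-(6-ethyl-4-hydroxy-5-methyl-2-oxo-2H-pyran-3-yl)-5,7-dihydroxy-8-(3-methylbut-2-en-1-yl)-2-phenyl-2,3-dihydro-4H-chromen-4-one (CNP0482269.1)
Conditions: HCl, MeOH, rt
Reagents that add atoms: none
Why: Acid-catalysed acetal exchange with methanol removes the MOM group of the vinylogous ester under conditions too mild to cyclise the prenyl group onto the 7-OH or to open ring C.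

**Compound list**

1 | methyl 3-oxopentanoate | CCC(=O)CC(=O)OC | starting material
2 | N-methoxy-N-methylpropanamide | CCC(=O)N(C)OC | starting material
3 | methyl 4-methyl-3,5-dioxoheptanoate (racemic) | CCC(=O)C(C)C(=O)CC(=O)OC | intermediate
4 | 6-ethyl-4-hydroxy-5-methyl-2H-pyran-2-one | CCc1oc(=O)cc(O)c1C | intermediate
5 | 6-ethyl-4-(methoxymethoxy)-5-methyl-2H-pyran-2-one | CCc1oc(=O)cc(OCOC)c1C | intermediate
6 | 3-bromo-6-ethyl-4-(methoxymethoxy)-5-methyl-2H-pyran-2-one | CCc1oc(=O)c(Br)c(OCOC)c1C | intermediate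
7 | 6-ethyl-4-(methoxymethoxy)-5-methyl-3-(4,4,5,5-tetramethyl-1,3,2-dioxaborolan-2-yl)-2H-pyran-2-one | CCc1oc(=O)c(B2OC(C)(C)C(C)(C)O2)c(OCOC)c1C | intermediate
8 | 2,4,6-trihydroxyacetophenone | CC(=O)c1c(O)cc(O)cc1O | starting material
9 | 3-chloro-3-methylbut-1-yne | CC(C)(Cl)C#C | starting material
10 | 1-[2,6-dihydroxy-4-(2-methylbut-3-yn-2-yloxy)phenyl]ethanone | CC(=O)c1c(O)cc(OC(C)(C)C#C)cc1O | intermediate
11 | benzyl bromide | BrCc1ccccc1 | starting material
12 | 1-[2-(benzyloxy)-6-hydroxy-4-(2-methylbut-3-yn-2-yloxy)phenyl]ethanone | CC(=O)c1c(O)cc(OC(C)(C)C#C)cc1OCc1ccccc1 | intermediate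
13 | 1-[6-(benzyloxy)-3-bromo-2-hydroxy-4-(2-methylbut-3-yn-2-yloxy)phenyl]ethanone | CC(=O)c1c(O)c(Br)c(OC(C)(C)C#C)cc1OCc1ccccc1 | intermediate
14 | 1-[6-(benzyloxy)-3-bromo-2-hydroxy-4-(2-methylbut-3-en-2-yloxy)phenyl]ethanone | CC(=O)c1c(O)c(Br)c(OC(C)(C)C=C)cc1OCc1ccccc1 | intermediate
15 | 4-acetyl-3-(benzyloxy)-6-bromo-5-hydroxy-2-(3-methylbut-2-en-1-yl)cyclohexa-3,5-dien-1-one (racemic, not isolated) | CC(=O)C1=C(OCc2ccccc2)C(CC=C(C)C)C(=O)C(Br)=C1O | intermediate
16 | 1-[2-(benzyloxy)-5-bromo-4,6-dihydroxy-3-(3-methylbut-2-en-1-yl)phenyl]ethanone | CC(=O)c1c(O)c(Br)c(O)c(CC=C(C)C)c1OCc1ccccc1 | intermediate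
17 | 1-[2-(benzyloxy)-5-[6-ethyl-4-(methoxymethoxy)-5-methyl-2-oxo-2H-pyran-3-yl]-4,6-dihydroxy-3-(3-methylbut-2-en-1-yl)phenyl]ethanone | CCc1oc(=O)c(-c2c(O)c(CC=C(C)C)c(OCc3ccccc3)c(C(C)=O)c2O)c(OCOC)c1C | intermediate
18 | 1-[2-(benzyloxy)-4,6-bis(tert-butyldimethylsilyloxy)-5-[6-ethyl-4-(methoxymethoxy)-5-methyl-2-oxo-2H-pyran-3-yl]-3-(3-methylbut-2-en-1-yl)phenyl]ethanone | CCc1oc(=O)c(-c2c(O[Si](C)(C)C(C)(C)C)c(CC=C(C)C)c(OCc3ccccc3)c(C(C)=O)c2O[Si](C)(C)C(C)(C)C)c(OCOC)c1C | intermediate
19 | 1-[aryl of 18]-4,4,4-trifluorobutane-1,3-dione (not isolated) | CCc1oc(=O)c(-c2c(O[Si](C)(C)C(C)(C)C)c(CC=C(C)C)c(OCc3ccccc3)c(C(=O)CC(=O)C(F)(F)F)c2O[Si](C)(C)C(C)(C)C)c(OCOC)c1C | intermediate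
20 | 2-diazo-1-[2-(benzyloxy)-4,6-bis(tert-butyldimethylsilyloxy)-5-[6-ethyl-4-(methoxymethoxy)-5-methyl-2-oxo-2H-pyran-3-yl]-3-(3-methylbut-2-en-1-yl)phenyl]ethanone | CCc1oc(=O)c(-c2c(O[Si](C)(C)C(C)(C)C)c(CC=C(C)C)c(OCc3ccccc3)c(c2O[Si](C)(C)C(C)(C)C)C(=O)C=[N+]=[N-])c(OCOC)c1C | intermediate
21 | (2S)-5,7-bis(tert-butyldimethylsilyloxy)-6-[6-ethyl-4-(methoxymethoxy)-5-methyl-2-oxo-2H-pyran-3-yl]-8-(3-methylbut-2-en-1-yl)-2-phenyl-2,3-dihydro-4H-chromen-4-one | CCc1oc(=O)c(-c2c(O[Si](C)(C)C(C)(C)C)c(CC=C(C)C)c3c(c2O[Si](C)(C)C(C)(C)C)C(=O)C[C@@H](c2ccccc2)O3)c(OCOC)c1C | intermediate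
22 | (2S)-6-[6-ethyl-4-(methoxymethoxy)-5-methyl-2-oxo-2H-pyran-3-yl]-5,7-dihydroxy-8-(3-methylbut-2-en-1-yl)-2-phenyl-2,3-dihydro-4H-chromen-4-one | CCc1oc(=O)c(-c2c(O)c(CC=C(C)C)c3c(c2O)C(=O)C[C@@H](c2ccccc2)O3)c(OCOC)c1C | intermediate
23 | (2S)-6-(6-ethyl-4-hydroxy-5-methyl-2-oxo-2H-pyran-3-yl)-5,7-dihydroxy-8-(3-methylbut-2-en-1-yl)-2-phenyl-2,3-dihydro-4H-chromen-4-one | CCc1oc(=O)c(-c2c(O)c(CC=C(C)C)c3c(c2O)C(=O)C[C@@H](c2ccccc2)O3)c(O)c1C | target

**Step count and risks**

Total step count: 16. Longest linear sequence: 11 steps (steps 6–16 from 2,4,6-trihydroxyacetophenone; equally steps 1–5 and 11–16 from methyl 3-oxopentanoate).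

Steps most likely to fail:

1. Step 14. The carbenoid may attack the lone pair of O1 instead of the C–H bond, which gives an oxonium ylide and then a 1,2-benzyl shift to a benzofuranone. The chiral ligands may also discriminate poorly between the two enantiotopic benzylic hydrogens. The fallback sets out from 18 and comes back at 21; it closes ring C before the stereocentre is set and no longer uses the benzyl carbon. MgBr2·OEt2 in PhMe/Et2O should cleave only the benzyl ether ortho to the ketone (chelation-assisted) and give the 2-hydroxyacetophenone F1. Condensation with Me2NCH(OMe)2 at 90 °C should give the enaminone F2, which closes under mild acid (PPTS, CH2Cl2) with loss of dimethylamine to the chromone F3. Asymmetric conjugate addition of PhB(OH)2 with Pd(OCOCF3)2 and the t-BuPyOx enantiomer that leads to 2S (NH4PF6, H2O, ClCH2CH2Cl, 60 °C) should then give 21.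

2. Step 11. Boronate 7 may undergo protodeboronation in aqueous base, and transmetalation to the doubly flanked aryl–palladium species may be slow, so that hydrodebromination of 16 takes over. The fallback sets out from 6 and 16 and comes back at 17; it replaces boron by tin and needs no base. Bromide 6 with (Bu3Sn)2 and Pd(PPh3)4 in PhMe at 100 °C should give the pyranonyl stannane F4, and copper-assisted Stille coupling of F4 with 16 (Pd(PPh3)4, CuI, DMF, 80 °C) should give 17.

3. Step 13. The amide base may deprotonate the 6-ethyl group of ring D in competition with the methyl ketone, and the silyl group on the ortho oxygen may migrate to the enolate oxygen before acylation. The fallback sets out from 18 and comes back at 20; it uses no strong base. Heating 18 with Me2NCH(OMe)2 in PhMe at 100 °C should give the enaminone F5, and p-toluenesulfonyl azide in MeCN at rt should add across the enamine and fragment to 20 and the N-sulfonyl formamidine.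

**Further compounds**

F1 | step 14 | 1-[4,6-bis(tert-butyldimethylsilyloxy)-5-[6-ethyl-4-(methoxymethoxy)-5-methyl-2-oxo-2H-pyran-3-yl]-2-hydroxy-3-(3-methylbut-2-en-1-yl)phenyl]ethanone | CCc1oc(=O)c(-c2c(O[Si](C)(C)C(C)(C)C)c(CC=C(C)C)c(O)c(C(C)=O)c2O[Si](C)(C)C(C)(C)C)c(OCOC)c1C
F2 | step 14 | (E)-1-[aryl of F1]-3-(dimethylamino)prop-2-en-1-one | CCc1oc(=O)c(-c2c(O[Si](C)(C)C(C)(C)C)c(CC=C(C)C)c(O)c(C(=O)/C=C/N(C)C)c2O[Si](C)(C)C(C)(C)C)c(OCOC)c1C
F3 | step 14 | 5,7-bis(tert-butyldimethylsilyloxy)-6-[6-ethyl-4-(methoxymethoxy)-5-methyl-2-oxo-2H-pyran-3-yl]-8-(3-methylbut-2-en-1-yl)-4H-chromen-4-one | CCc1oc(=O)c(-c2c(O[Si](C)(C)C(C)(C)C)c(CC=C(C)C)c3occc(=O)c3c2O[Si](C)(C)C(C)(C)C)c(OCOC)c1C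
F4 | step 11 | 6-ethyl-4-(methoxymethoxy)-5-methyl-3-(tributylstannyl)-2H-pyran-2-one | CCc1oc(=O)c([Sn](CCCC)(CCCC)CCCC)c(OCOC)c1C
F5 | step 13 | (E)-1-[2-(benzyloxy)-4,6-bis(tert-butyldimethylsilyloxy)-5-[6-ethyl-4-(methoxymethoxy)-5-methyl-2-oxo-2H-pyran-3-yl]-3-(3-methylbut-2-en-1-yl)phenyl]-3-(dimethylamino)prop-2-en-1-one | CCc1oc(=O)c(-c2c(O[Si](C)(C)C(C)(C)C)c(CC=C(C)C)c(OCc3ccccc3)c(C(=O)/C=C/N(C)C)c2O[Si](C)(C)C(C)(C)C)c(OCOC)c1C
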